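Each quinone is an over-oxidised 2,5-dialkylresorcinol. The C-methyl carbon lies para to the tether-bearing carbon. The C–OMe carbon and one C=O carbon flank the methyl-bearing carbon in ring A and the tether-bearing carbon in ring B. Both rings are therefore traced back to cyclohexane-1,3-diones, and each is opened into an enone and a malonate. In one pot, two malonates add to a linear C24 bis-enone (ethyl alkenyl ketone at one end, crotonyl ketone at the other, fifteen CH2 groups between). Both adducts then ring-close, giving two carbocycles and four C–C bonds with the head-to-tail substitution fixed. The two missing oxygens per ring enter later at the free ring CH positions.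

Key step: step 7

Remark: the target (C30H42O8) has no stereocentre and no stereogenic double bond, so it is achiral and no enantiomer has to be selected; stereocentres in intermediates are carried as mixtures and all vanish on aromatisation.
Ring locants in the Why lines: C-1 and C-3 are the dione carbons, C-2 lies between them, C-5 is para to C-2; ring A has CH3 at C-2 and the tether at C-5, ring B the reverse.

Step 1
Reactants: 1 hexadecane-1,16-diol
Product: 2 16-bromohexadecan-1-ol
Conditions: 48% aq HBr (1.2 equiv), toluene, reflux
Reagents that add atoms: hydrogen bromide, Br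
Why: SN2 displacement of one protonated hydroxyl by bromide in the two-phase HBr/toluene system is the standard monobromination of α,ω-diols, and the bromo alcohol is easily separated from residual diol and dibromide.

Step 2
Reactants: 2 16-bromohexadecan-1-ol
Product: 3 tert-butyl[(16-bromohexadecyl)oxy]dimethylsilane
Conditions: TBSCl, imidazole, CH2Cl2, rt
Reagents that add atoms: tert-butyldimethylsilyl chloride, CC(C)(C)[Si](C)(C)Cl
Why: Imidazole-promoted O-silylation removes the only acidic proton, and a primary TBS ether survives magnesium insertion and the Grignard reagent of step 3.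

Step 3
Reactants: 3 tert-butyl[(16-bromohexadecyl)oxy]dimethylsilane, 4 (E)-crotonaldehyde
Product: 6 (E)-20-[(tert-butyldimethylsilyl)oxy]icos-2-en-4-ol (racemic), via Grignard reagent 5 (not isolated)
Conditions: Mg, I2 (cat.), THF, reflux; then 4, −78 → 0 °C; aq NH4Cl
Reagents that add atoms: (E)-crotonaldehyde (4), C/C=C/C=O
Why: Magnesium insertion and 1,2-addition of the hard alkyl Grignard reagent to the enal carbonyl (Grignard addition) should give the secondary allylic alcohol, whose new carbinol centre forms racemic and is removed by the oxidation in step 5.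

Step 4
Reactants: 6 (E)-20-[(tert-butyldimethylsilyl)oxy]icos-2-en-4-ol
Product: 7 (E)-icos-18-ene-1,17-diol (racemic)
Conditions: TBAF (1.2 equiv), THF, 0 °C → rt
Reagents that add atoms: none
Why: Fluoride-driven Si–O cleavage frees the primary alcohol under non-acidic conditions, so the ionisable allylic alcohol is neither transposed nor etherified.

Step 5
Reactants: 7 (E)-icos-18-ene-1,17-diol
Product: 8 (E)-17-oxoicos-18-enal
Conditions: Dess–Martin periodinane (2.5 equiv), CH2Cl2, 0 °C → rt
Reagents that add atoms: none
Why: Dess–Martin oxidation converts the primary alcohol into the aldehyde and the allylic carbinol into the (E)-enone in one operation, without over-oxidation or alkene isomerisation, and it deletes the only stereocentre.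

Step 6
Reactants: 8 (E)-17-oxoicos-18-enal, 9 1-(triphenyl-λ5-phosphanylidene)butan-2-one
Product: 10 (4E,22E)-tetracosa-4,22-diene-3,21-dione
Conditions: 9 (1.2 equiv), toluene, 80 °C
Reagents that add atoms: 1-(triphenyl-λ5-phosphanylidene)butan-2-one (9), CCC(=O)C=P(c1ccccc1)(c1ccccc1)c1ccccc1
Why: Wittig olefination with an acyl-stabilised ylide engages the aldehyde but not the much less electrophilic conjugated ketone and gives the (E)-enone, as is usual for stabilised ylides.

Step 7
Reactants: 10 (4E,22E)-tetracosa-4,22-diene-3,21-dione, 11 dimethyl malonate (two units incorporated)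
Product: 13 methyl 6-{14-[3-(methoxycarbonyl)-4-methyl-2,6-dioxocyclohexyl]tetradecyl}-3-methyl-2,4-dioxocyclohexane-1-carboxylate (diastereomer/enol mixture), via bis-Michael adduct 12 (not isolated)
Conditions: 11 (3 equiv), NaOMe (3 equiv), MeOH, rt; 10 in THF added; reflux; then cold 1 M HCl
Reagents that add atoms: dimethyl malonate (11), COC(=O)CC(=O)OC
Why: Sodiomalonate adds reversibly to the β-carbon of each enone (C-5 and C-23 of 10) to give 12, whose ketones then enolise on the side remote from the new bond, at the ethyl CH2 (C-2) and at the chain CH2 (C-20), and each enolate is acylated by one malonate ester with loss of methoxide. This is the Michael–Claisen (Dieckmann-type) annulation of malonates with alkenyl ketones, the long-established entry to dimedone-type diones and to 5-alkyl- and 2,5-dialkylresorcinol precursors, run here at two independent termini that a fifteen-carbon spacer keeps from interfering. Each ring closes in the 6-(enolendo)-exo-trig mode, the only alternative (attack through the inner α-carbon) being a strained four-membered ring. All equilibria are drained by deprotonation of each new 2-alkyl-1,3-dione at C-2, which consumes one methoxide per ring. The new ring stereocentres (C-2, C-4 and C-5 of each ring) are set only by base equilibration, are not needed, and are removed in steps 8–10. The selectivities required are 1,4- over 1,2-addition and malonate addition over enone self-condensation, both secured by an excess of the soft and far more acidic donor preformed as its sodium salt, while the head-to-tail placement of methyl and tether follows from the side of each ketone on which the alkene lies, C-20 becoming a ring atom so that fourteen CH2 groups remain in the tether.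

Step 8
Reactants: 13 bis(keto ester)
Product: 15 2-[14-(4-methyl-3,5-dioxocyclohexyl)tetradecyl]-5-methylcyclohexane-1,3-dione, via bis(keto acid) 14 (not isolated)
Conditions: 2 M aq NaOH, MeOH–THF, reflux; then 6 M HCl to pH 1, 70 °C
Reagents that add atoms: none
Why: Saponification proceeds while the ring carbonyls are shielded from retro-Claisen attack as diketonates, and on acidification the β-keto acids 14 lose CO2 through the usual cyclic transition state, as in the classical dimedone sequence.

Step 9
Reactants: 15 bis(cyclohexane-1,3-dione)
Product: 16 3-methoxy-2-[14-(3-methoxy-4-methyl-5-oxocyclohex-3-en-1-yl)tetradecyl]-5-methylcyclohex-2-en-1-one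
Conditions: HC(OMe)3, TsOH·H2O (cat.), MeOH, rt → 50 °C
Reagents that add atoms: methanol, CO, with trimethyl orthoformate, COC(OC)OC, as water scavenger and equivalent methoxy source
Why: Acid-catalysed enol etherification of a vinylogous acid stops at the vinylogous ester, and because each 2,5-disubstituted dione has a mirror plane through C-2 and C-5, either carbonyl leads to the same constitution with OMe next to the C-2 substituent.

Step 10
Reactants: 16 bis(3-methoxycyclohexenone)
Product: 18 3-methoxy-2-[14-(3-hydroxy-5-methoxy-4-methylphenyl)tetradecyl]-5-methylphenol, via bis(silyl dienol ether) 17 (not isolated)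
Conditions: LDA (2.5 equiv), THF, −78 °C; TMSCl, −78 → 0 °C; solvent switch; Pd(OAc)2 (2.1 equiv), MeCN–THF, rt
Reagents that add atoms: none
Why: Kinetic α′-deprotonation at C-6 (Stork–Danheiser regiochemistry) and O-silylation give 17, whose Saegusa–Ito oxidation (oxo-π-allylpalladium, syn β-hydride elimination of the C-5 hydrogen) adds the second ring double bond, after which tautomerisation to the phenol is spontaneous, erases the last stereocentres and leaves the O-methyl group in place.

Step 11
Reactants: 18 bis(3-methoxyphenol)
Product: 19 1-(5-methoxy-4-methyl-3,6-dioxocyclohexa-1,4-dien-1-yl)-14-(2-methoxy-4-methyl-3,6-dioxocyclohexa-1,4-dien-1-yl)tetradecane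
Conditions: (KSO3)2NO (5 equiv), KH2PO4 buffer, H2O–acetone–THF, rt
Reagents that add atoms: potassium nitrosodisulfonate, [K+].[K+].[O]N(S(=O)(=O)[O-])S(=O)(=O)[O-]
Why: In the Teuber oxidation the phenoxyl radical couples with a second nitrosodisulfonate at the free para carbon C-4 and collapses to the p-quinone, as known for 5-alkylresorcinol monomethyl ethers, which give 2-methoxy-6-alkylbenzoquinones.

Step 12
Reactants: 19 bis(methoxyquinone)
Product: 20 1-(2,3,6-triacetoxy-5-methoxy-4-methylphenyl)-14-(3,5,6-triacetoxy-2-methoxy-4-methylphenyl)tetradecane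
Conditions: Ac2O, conc. H2SO4 (cat.), 0 °C → rt
Reagents that add atoms: acetic anhydride, CC(=O)OC(C)=O
Why: In the Thiele–Winter acetoxylation the activated quinone takes up acetate at its only CH (C-6), which is also the electronically favoured site because it is β to the C-4 carbonyl that the vinylogous-ester methoxy group does not deactivate, and enolisation plus acetylation trap the adduct as an air-stable triacetate, with precedent on methoxy(alkyl)benzoquinones.

Step 13
Reactants: 20 hexaacetate
Product: 22 1-(2-hydroxy-5-methoxy-4-methyl-3,6-dioxocyclohexa-1,4-dien-1-yl)-14-(5-hydroxy-2-methoxy-4-methyl-3,6-dioxocyclohexa-1,4-dien-1-yl)tetradecane (target), via bis(benzenetriol) 21 (not isolated)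
Conditions: K2CO3, MeOH–THF, air, rt; then 1 M HCl
Reagents that add atoms: none
Why: Zemplén-type methanolysis of the six aryl acetates frees the 1,2,4-benzenetriols 21, which autoxidise at once in basic methanol to fully substituted hydroxyquinone anions that, as vinylogous carboxylates, resist attack at the methoxy carbon until acidification releases 22.

Compound list
1 | hexadecane-1,16-diol | OCCCCCCCCCCCCCCCCO | starting material
2 | 16-bromohexadecan-1-ol | OCCCCCCCCCCCCCCCCBr | intermediate
3 | tert-butyl[(16-bromohexadecyl)oxy]dimethylsilane | CC(C)(C)[Si](C)(C)OCCCCCCCCCCCCCCCCBr | intermediate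
4 | (E)-crotonaldehyde | C/C=C/C=O | starting material
5 | {16-[(tert-butyldimethylsilyl)oxy]hexadecyl}magnesium bromide | CC(C)(C)[Si](C)(C)OCCCCCCCCCCCCCCCC[Mg]Br | intermediate
6 | (E)-20-[(tert-butyldimethylsilyl)oxy]icos-2-en-4-ol, racemic | C/C=C/C(O)CCCCCCCCCCCCCCCCO[Si](C)(C)C(C)(C)C | intermediate
7 | (E)-icos-18-ene-1,17-diol, racemic | C/C=C/C(O)CCCCCCCCCCCCCCCCO | intermediate
8 | (E)-17-oxoicos-18-enal | C/C=C/C(=O)CCCCCCCCCCCCCCCC=O | intermediate
9 | 1-(triphenyl-λ5-phosphanylidene)butan-2-one | CCC(=O)C=P(c1ccccc1)(c1ccccc1)c1ccccc1 | starting material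
10 | (4E,22E)-tetracosa-4,22-diene-3,21-dione | CCC(=O)/C=C/CCCCCCCCCCCCCCCC(=O)/C=C/C | intermediate
11 | dimethyl malonate | COC(=O)CC(=O)OC | starting material
12 | tetramethyl 2,2'-(3,21-dioxotetracosane-5,23-diyl)dimalonate, diastereomer mixture | CCC(=O)CC(CCCCCCCCCCCCCCCC(=O)CC(C)C(C(=O)OC)C(=O)OC)C(C(=O)OC)C(=O)OC | intermediate
13 | methyl 6-{14-[3-(methoxycarbonyl)-4-methyl-2,6-dioxocyclohexyl]tetradecyl}-3-methyl-2,4-dioxocyclohexane-1-carboxylate, diastereomer/enol mixture | CC1C(=O)CC(CCCCCCCCCCCCCCC2C(=O)CC(C)C(C(=O)OC)C2=O)C(C(=O)OC)C1=O | intermediate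
14 | 6-[14-(3-carboxy-4-methyl-2,6-dioxocyclohexyl)tetradecyl]-3-methyl-2,4-dioxocyclohexane-1-carboxylic acid, mixture | CC1C(=O)CC(CCCCCCCCCCCCCCC2C(=O)CC(C)C(C(=O)O)C2=O)C(C(=O)O)C1=O | intermediate
15 | 2-[14-(4-methyl-3,5-dioxocyclohexyl)tetradecyl]-5-methylcyclohexane-1,3-dione, mixture | CC1C(=O)CC(CCCCCCCCCCCCCCC2C(=O)CC(C)CC2=O)CC1=O | intermediate
16 | 3-methoxy-2-[14-(3-methoxy-4-methyl-5-oxocyclohex-3-en-1-yl)tetradecyl]-5-methylcyclohex-2-en-1-one, mixture | CC1=C(OC)CC(CCCCCCCCCCCCCCC2=C(OC)CC(C)CC2=O)CC1=O | intermediate
17 | bis(trimethylsilyl dienol ether) of 16 (each ring: OSiMe3 at C-1, C-1=C-6 and C-2=C-3 double bonds) | CC1=C(OC)CC(CCCCCCCCCCCCCCC2=C(OC)CC(C)C=C2O[Si](C)(C)C)C=C1O[Si](C)(C)C | intermediate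
18 | 3-methoxy-2-[14-(3-hydroxy-5-methoxy-4-methylphenyl)tetradecyl]-5-methylphenol | COc1cc(CCCCCCCCCCCCCCc2c(O)cc(C)cc2OC)cc(O)c1C | intermediate
19 | 1-(5-methoxy-4-methyl-3,6-dioxocyclohexa-1,4-dien-1-yl)-14-(2-methoxy-4-methyl-3,6-dioxocyclohexa-1,4-dien-1-yl)tetradecane | COC1=C(C)C(=O)C=C(CCCCCCCCCCCCCCC2=C(OC)C(=O)C(C)=CC2=O)C1=O | intermediate
20 | 1-(2,3,6-triacetoxy-5-methoxy-4-methylphenyl)-14-(3,5,6-triacetoxy-2-methoxy-4-methylphenyl)tetradecane | COc1c(C)c(OC(C)=O)c(OC(C)=O)c(CCCCCCCCCCCCCCc2c(OC)c(OC(C)=O)c(C)c(OC(C)=O)c2OC(C)=O)c1OC(C)=O | intermediate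
21 | 1-(2,3,6-trihydroxy-5-methoxy-4-methylphenyl)-14-(3,5,6-trihydroxy-2-methoxy-4-methylphenyl)tetradecane | COc1c(C)c(O)c(O)c(CCCCCCCCCCCCCCc2c(OC)c(O)c(C)c(O)c2O)c1O | intermediate
22 | 1-(2-hydroxy-5-methoxy-4-methyl-3,6-dioxocyclohexa-1,4-dien-1-yl)-14-(5-hydroxy-2-methoxy-4-methyl-3,6-dioxocyclohexa-1,4-dien-1-yl)tetradecane (CNP0159949.0, achiral) | COC1=C(C)C(=O)C(O)=C(CCCCCCCCCCCCCCC2=C(OC)C(=O)C(C)=C(O)C2=O)C1=O | target

Total steps: 13. Longest linear sequence: 13 steps (1 → 22). Compounds 4, 9 and 11 enter as purchased materials.

Steps most likely to fail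

Step 7. One terminus may lag behind the other. Malonate may be lost again by retro-Michael reaction before the slower Claisen closure through a secondary α-carbon. Free methoxide may also trigger self-condensation of the enones. The fallback sets out from 10 and separates the two bond-forming events. Conjugate addition is run under catalytic soft-base conditions with no stoichiometric alkoxide present (excess 11, catalytic DBU or K2CO3, THF, rt), and the open-chain adduct 12 is this time isolated and purified. A separate twofold Claisen closure with stoichiometric NaOMe in MeOH–toluene, with methanol distilled off, followed by acidification, returns to the route at 13.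

Step 12. Addition to a trisubstituted, donor-bearing quinone may be sluggish, so that acid-induced exchange of the methoxy group for acetate takes over and the OMe/OH information is lost. The fallback sets out from 19 and changes the polarity of the oxygenation. Weitz–Scheffer epoxidation (t-BuOOH, Triton B, THF, 0 °C) attacks only the CH=C(alkyl) bond, because the methoxy-bearing double bond is tetrasubstituted and electron-rich, and it gives the bis(quinone epoxide) F1. Acid-promoted isomerisation of F1 (H2SO4 on silica, or brief cold conc. H2SO4), of the type that turns menadione oxide into phthiocol, leaves the oxygen on the former CH carbon and comes back to the route directly at 22, bypassing 20 and 21.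

Step 10. Double enolisation and silylation may be incomplete, or the silyl dienol ethers may hydrolyse before palladation, which would leave half-aromatised material. The fallback sets out from 13 and aromatises with the esters still in place. Bromination–dehydrobromination (Br2, AcOH, 0 °C, then heat), the method used for dihydro-β-resorcylates, gives the bis(β-resorcylate) F2. MeI/K2CO3 in acetone methylates only the hydroxyl para to each ester, because the ortho hydroxyl is chelated, and this gives the bis(4-O-methyl ether) F3. Saponification with protodecarboxylation (KOH, aq. ethylene glycol, heat, then acid) comes back to the route at 18 and replaces steps 8–10.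

Further compounds
F0 | step 7 | none | none
F1 | step 12 | bis-epoxide of 19 at both CH=C(alkyl) bonds (cis-fused oxiranes, diastereomer mixture) | COC1=C(C)C(=O)C2OC2(CCCCCCCCCCCCCCC3=C(OC)C(=O)C4(C)OC4C3=O)C1=O
F2 | step 10 | methyl 2,4-dihydroxy-6-{14-[2,6-dihydroxy-3-(methoxycarbonyl)-4-methylphenyl]tetradecyl}-3-methylbenzoate | Cc1c(O)cc(CCCCCCCCCCCCCCc2c(O)cc(C)c(C(=O)OC)c2O)c(C(=O)OC)c1O
F3 | step 10 | methyl 2-hydroxy-6-{14-[2-hydroxy-6-methoxy-3-(methoxycarbonyl)-4-methylphenyl]tetradecyl}-4-methoxy-3-methylbenzoate | COc1cc(CCCCCCCCCCCCCCc2c(OC)cc(C)c(C(=O)OC)c2O)c(C(=O)OC)c(O)c1C
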